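## The problem

Compound 16, 2-hydroxy-4-methoxy-6-(2-oxotridecyl)benzoic acid, is a benzene ring with four substituents in a 1,2,3,5 pattern: the carboxyl group on C1, a free hydroxyl on C2, a methoxy group on C4 and the 2-oxotridecyl chain on C6. It has no second ring and no stereocentre, so the difficulty is regiochemical and chemoselective only. The three contiguous substituents on C6, C1 and C2 must be placed without ambiguity, and the two ring oxygens, equivalent in any simple resorcinol precursor, must end up different (OH on C2, OMe on C4). The sensitive region is the arylacetone unit. Its benzylic CH2 is acidic, dehydrating acid closes the ketone onto the neighbouring carboxyl as an enol lactone (isocoumarin), and base can drive aldol addition onto any electrophilic carbon placed on C1. The finished acid is an electron-rich salicylic acid that loses CO2 when heated in acid, so the last operations must be cold and short. The enabling feature is that the carboxyl carbon on C1 and the chain CH2 on C6 are carbon substituents on neighbouring ring carbons, with oxygen on C2 on one side only. A 3-alkoxyaryne spanning C1 and C6 gives exactly this when a carbon nucleophile and an acyl group add across it, and the alkoxy group decides which goes where.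

## Retrosynthesis

**16 to 15.** The last bond cut is the O–CH3 bond on C2, leading back to dimethyl ether 15. Keeping both oxygens as methyl ethers leaves the arene building block symmetrical until C1 is defined. A different protecting group on the C2 oxygen would break that symmetry at the phenol stage and create a regiochemical problem in the ring silylation. 15 is hardly smaller, but it keeps the free salicylic acid out of every earlier step. The forward reaction must cleave the ether beside the carboxyl and spare the one on C4, which is asked of chelation to a boron Lewis acid.

**15 to 14.** The carboxyl group of 15 is traced to the trifluoroacetyl group of 14, the C(O)–CF3 bond being broken forward by aqueous base. This detour is imposed by the next cut: the future carboxyl carbon must arrive as an acyl group more electrophilic than the undecyl ketone, which an ester is not. The forward reaction must be faster than aldol addition of the side-chain enolate to the same carbonyl.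

**14 to 8 and 11.** Two bonds of 14 are cut together, C6–CH2 and C1–C(acyl). The ring goes back to aryne 12, released from silyl triflate 8, and the chain plus the acyl carbon go back to diketone 11. Cutting only C6–CH2 (arylation of a ketone enolate by a 2-halobenzoate) or only C1–C(O) (metalation and carboxylation of an arylacetone) would need a tetrasubstituted, differentially functionalised arene. It would also expose the acidic benzylic ketone to a metal base. The double cut needs only a symmetrical phenol derivative and a 1,3-diketone. The forward reaction must bond the central carbon of 11 to C6 and not to C1, which is asked of the C2 methoxy group. It must also transfer the trifluoroacetyl and not the dodecanoyl group, which happens through the four-membered alkoxide 13.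

**11 to 9 and 10.** The C2–C3 bond of the diketone is cut, giving methyl ketone 9 and ester 10. No other cut gives two commercial liquids in one step. The forward condensation must acylate the methyl and not the methylene side of 9.

**8 to 6.** The O–S bond of the triflate is cut and the oxygen is traced to the carbamate oxygen of 6, through phenol 7. Exchanging carbamate for triflate in one flask avoids isolating 7, whose aryl–silicon bond is acid-labile.

**6 to 2.** The C–Si bond on the ring carbon between the carbamate and a methoxy group is cut. The two such positions of 2 are equivalent, so ortho-metalation (through 3, 4 and 5) has only one productive site. Ring bromination would need an isomer separation and is the weaker neighbour.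

**2 to 1.** The carbamate C–O bond is cut, leaving commercial phenol 1. The secondary carbamate is chosen because it directs metalation strongly and leaves under mild base.

## Roads not taken

Alternative 1: The cut is ring bond C1–C6, the arene being made from an open chain. Diketo-dioxinone A1, with its far ketone masked as a dioxolane, would be treated with an amine base and then mild acid. The dioxinone C–H carbon adds to the 4-oxo group of the side chain, water is lost, and benzodioxinone A2 results.
- Merits: A2 has the C4 oxygen free while the C2 oxygen and the carboxyl are tied together as an acetonide. O-methylation at C4 and unmasking therefore need no selective ether cleavage, and the ring forms under very mild conditions.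
- Weak points: A1 is a sensitive polycarbonyl chain that takes four to five steps to assemble. The dioxolane is indispensable, because a free ketone would offer competing aldol closures. Hindered benzodioxinones open only in forcing hydroxide, which meets the same base-sensitive arylacetone at the end.
- Comparison: on oxygen differentiation this road is better than the chosen one, which relies on the chelation-controlled step 7. The chosen plan sets against it a shorter count (seven steps against about nine), a ring bought ready-made in 1, and both ring–carbon bonds made in one step.

Alternative 2: The cut is the enol-lactone C–O bond and, behind it, the C6–C(sp) bond. Alkynyl acid A3 would come from a Sonogashira coupling of a brominated dimethoxybenzoate ester with the C13 terminal alkyne, then saponification. A cationic monovalent gold catalyst from AuCl(PPh3) and AgOTf would cyclise it: the carboxyl oxygen adds to the distal alkyne carbon (6-endo-dig) to give isocoumarin A4, which hydroxide opens to 15.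
- Merits: every step belongs to a thoroughly established class. The ketone travels masked as an alkyne and then as an enol lactone, so no free arylacetone is exposed until the end. A4 is a robust substrate for demethylation beside the lactone carbonyl.
- Weak points: the arene must be made already brominated and carboxylated, about three steps. 5-Exo-dig closure to the alkylidene phthalide competes, and its hydrolysis would put the ketone on the benzylic carbon, the wrong constitutional isomer. A doubly ortho-substituted ester must be saponified.
- Comparison: in step-by-step reliability this road is at least the equal of the chosen plan and probably better, and its end game is the same. The chosen plan sets against it one metal-free operation that forms both ring–carbon bonds from a symmetrical phenol, regiochemistry fixed by the aryne and not by a pre-functionalised arene, and about one step fewer.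

Alternative 3: The cuts are ring bonds C5–C6 and C1–C2. Diene A5 and alkynoate A6, whose ketone is held as a dithiane, would be heated together. The diene CH2 terminus bonds to the alkynoate β-carbon, the acetal methoxy group is eliminated, and desilylation on acidic work-up gives benzoate A7.
- Merits: A7 already carries OH on C2 and OMe on C4, delivered by the polarity of the two partners. There is no aryne and no selective demethylation.
- Weak points: β-alkyl alkynoates are sluggish dienophiles and need prolonged heating that the labile diene tolerates badly. The propargylic dithiane of A6 can isomerise to an allene. A5 and A6 together take about five steps. Afterwards a hydrogen-bonded, doubly ortho-substituted methyl salicylate must be saponified, and the dithiane must be removed with electrophilic or oxidising reagents beside an electron-rich phenol.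
- Comparison: better than the chosen plan on oxygen differentiation and equal in forming two ring bonds in the key step. It is longer (about eight steps), and its key step is doubtful in reactivity, not only in selectivity. In the chosen plan the open questions are selectivities that the substrate itself answers.

Key step: step 5

Assumption: 16 is taken as the open keto acid drawn and not as its enol lactone, so acidic work-ups are kept cold and dilute.

## Route

Step 1
Reactants: 1 3,5-dimethoxyphenol
Product: 2 3,5-dimethoxyphenyl N-(propan-2-yl)carbamate
Conditions: i-PrNCO, Et3N (cat.), CH2Cl2, rt
Reagents that add atoms: isopropyl isocyanate, CC(C)N=C=O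
Why: Amine-catalysed addition of the phenol O–H to the isocyanate (O-carbamoylation) installs a secondary carbamate that directs ortho-metalation and later leaves under mild base; nothing else in 1 reacts.

Step 2
Reactants: 2 3,5-dimethoxyphenyl N-(propan-2-yl)carbamate
Product: 6 3,5-dimethoxy-2-(trimethylsilyl)phenyl N-(propan-2-yl)carbamate, via N-silyl carbamate 3 (not isolated), via aryllithium 4 (not isolated), via disilyl carbamate 5 (not isolated)
Conditions: TBSOTf, TMEDA, Et2O, 0 °C to rt; n-BuLi, TMEDA, −78 °C; TMSCl, −78 °C to rt; aq. NaHSO4
Reagents that add atoms: chlorotrimethylsilane, C[Si](C)(C)Cl; tert-butyldimethylsilyl trifluoromethanesulfonate, CC(C)(C)[Si](C)(C)OS(=O)(=O)C(F)(F)F (silyl group in 3, 4 and 5 only); n-butyllithium, [Li]CCCC (lithium in 4 only)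
Why: Directed ortho-metalation: N-silylation gives 3 with no N–H, and n-BuLi/TMEDA then removes the ring proton between the strongly coordinating carbamate and a methoxy group (two equivalent sites) in preference to the one between the two methoxy groups. At −78 °C aryllithium 4 should be trapped by TMSCl before anionic Fries rearrangement, and mild aqueous acid removes the labile N-silyl group of 5.

Step 3
Reactants: 6 3,5-dimethoxy-2-(trimethylsilyl)phenyl N-(propan-2-yl)carbamate
Product: 8 3,5-dimethoxy-2-(trimethylsilyl)phenyl trifluoromethanesulfonate, via silylphenol 7 (not isolated)
Conditions: DBU, Et2NH, MeCN, 40 °C; then PhNTf2, rt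
Reagents that add atoms: N-phenylbis(trifluoromethanesulfonimide), O=S(=O)(N(c1ccccc1)S(=O)(=O)C(F)(F)F)C(F)(F)F
Why: DBU deprotonates the carbamate N–H and the aryloxide is expelled (E1cB elimination), the isocyanate being scavenged by Et2NH as a urea; the phenoxide of 7 is then O-triflated in the same flask. The conditions are basic throughout, so the acid-labile aryl–silicon bond of 7 should survive.

Step 4
Reactants: 9 tridecan-2-one; 10 ethyl trifluoroacetate
Product: 11 1,1,1-trifluoropentadecane-2,4-dione
Conditions: NaOEt, MTBE, 0 °C to rt; then 1 M HCl
Reagents that add atoms: none
Why: Crossed Claisen condensation: the ester cannot enolise and is strongly electrophilic, and under reversible alkoxide conditions acylation should settle on the methyl side of 9, because the linear diketonate is the less hindered and more stable salt while a branched adduct reverts by retro-Claisen cleavage. Acid work-up releases 11, which exists largely as its enol.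

Step 5
Reactants: 8 3,5-dimethoxy-2-(trimethylsilyl)phenyl trifluoromethanesulfonate; 11 1,1,1-trifluoropentadecane-2,4-dione
Product: 14 1-[3,5-dimethoxy-2-(trifluoroacetyl)phenyl]tridecan-2-one, via 3,5-dimethoxybenzyne 12 (not isolated), via benzocyclobutenoxide 13 (not isolated)
Conditions: CsF (2.5 equiv), 8 (1.25 equiv), MeCN (0.2 M), 80 °C
Reagents that add atoms: caesium fluoride, [Cs+].[F-] (caesium counter-ion of 13 only)
Why: Fluoride from CsF attacks silicon in 8 and triflate leaves from the neighbouring carbon, releasing aryne 12 slowly because the salt is sparingly soluble in MeCN. The central carbon of the caesium enolate of 11 adds to the aryne carbon remote from the flanking methoxy group (C6 of the target), the site opened by the ring distortion this methoxy group causes, so the aryl anion develops on C1 where the adjacent C–O bond stabilises it inductively. The anion then adds to the trifluoromethyl ketone carbonyl in a 4-exo-trig closure to give benzocyclobutenoxide 13; this ring is transient and its two stereocentres are of no consequence, since 13 fragments at once (retro-aldol opening of the strained ring) to the aryl trifluoromethyl ketone and the aryl-conjugated enolate of the undecyl ketone, which unreacted 11 protonates to 14. No ring and no stereocentre therefore remain in the product. The closest known reaction type is the fluoride-induced acyl-alkylation of arynes by β-ketoesters and 1,3-diketones, a formal insertion of the aryne into the C–C bond between the central carbon and the more electrophilic carbonyl group. Two selectivities are needed: the site of attack on the aryne, secured by the methoxy group beside the triple bond (the second methoxy group lies meta to the attacked carbon and does not oppose it), and the choice of migrating acyl group, secured by the trifluoromethyl ketone being far more electrophilic than the dialkyl ketone. A slight excess of 8 over 11 and moderate dilution are meant to limit protonation of the aryl anion by free 11 before it closes, which would end in simple α-arylation.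

Step 6
Reactants: 14 1-[3,5-dimethoxy-2-(trifluoroacetyl)phenyl]tridecan-2-one
Product: 15 2,4-dimethoxy-6-(2-oxotridecyl)benzoic acid
Conditions: 2 M aq. KOH, THF, rt to 50 °C, under Ar; then cold 1 M HCl to pH 3
Reagents that add atoms: potassium hydroxide, [K+].[OH-]
Why: Haloform-type cleavage of an aryl trifluoromethyl ketone: hydroxide adds to the very electrophilic carbonyl and the tetrahedral adduct expels trifluoromethyl anion, protonated to fluoroform, leaving the carboxylate. In strong aqueous base the ketone is held almost wholly as its unreactive hydrate anion, so aldol addition of the side-chain enolate should not compete; methanol is avoided so that no hindered methyl ester forms. Cold acidification to pH 3 frees the acid without closing the enol lactone.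

Step 7
Reactants: 15 2,4-dimethoxy-6-(2-oxotridecyl)benzoic acid
Product: 16 2-hydroxy-4-methoxy-6-(2-oxotridecyl)benzoic acid
Conditions: BCl3 (1 M in CH2Cl2, 2.5 equiv), CH2Cl2, −78 to 0 °C; then ice-water
Reagents that add atoms: none
Why: Chelation-controlled ether cleavage: BCl3 binds the carboxyl group as an acyloxyborane and then the neighbouring C2 methoxy oxygen in a six-membered chelate, and chloride removes that methyl group, whereas the C4 methoxy group has no carbonyl neighbour and should stay at or below 0 °C. Hydrolysis of the chelate in ice-water releases 16 without heating, which guards against decarboxylation and lactonisation.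

## Compound list

1 | 3,5-dimethoxyphenol | COc1cc(O)cc(OC)c1 | starting material
2 | 3,5-dimethoxyphenyl N-(propan-2-yl)carbamate | COc1cc(OC)cc(OC(=O)NC(C)C)c1 | intermediate
3 | 3,5-dimethoxyphenyl N-(tert-butyldimethylsilyl)-N-(propan-2-yl)carbamate | COc1cc(OC)cc(OC(=O)N(C(C)C)[Si](C)(C)C(C)(C)C)c1 | intermediate
4 | [2-({[tert-butyl(dimethyl)silyl](propan-2-yl)carbamoyl}oxy)-4,6-dimethoxyphenyl]lithium | COc1cc(OC)c([Li])c(OC(=O)N(C(C)C)[Si](C)(C)C(C)(C)C)c1 | intermediate
5 | 3,5-dimethoxy-2-(trimethylsilyl)phenyl N-(tert-butyldimethylsilyl)-N-(propan-2-yl)carbamate | COc1cc(OC)c([Si](C)(C)C)c(OC(=O)N(C(C)C)[Si](C)(C)C(C)(C)C)c1 | intermediate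
6 | 3,5-dimethoxy-2-(trimethylsilyl)phenyl N-(propan-2-yl)carbamate | COc1cc(OC)c([Si](C)(C)C)c(OC(=O)NC(C)C)c1 | intermediate
7 | 3,5-dimethoxy-2-(trimethylsilyl)phenol | COc1cc(OC)c([Si](C)(C)C)c(O)c1 | intermediate
8 | 3,5-dimethoxy-2-(trimethylsilyl)phenyl trifluoromethanesulfonate | COc1cc(OC)c([Si](C)(C)C)c(OS(=O)(=O)C(F)(F)F)c1 | intermediate
9 | tridecan-2-one | CCCCCCCCCCCC(C)=O | starting material
10 | ethyl trifluoroacetate | CCOC(=O)C(F)(F)F | starting material
11 | 1,1,1-trifluoropentadecane-2,4-dione | CCCCCCCCCCCC(=O)CC(=O)C(F)(F)F | intermediate
12 | 3,5-dimethoxybenzyne (1,2-didehydro-3,5-dimethoxybenzene) | COC1=CC(OC)=CC#C1 | intermediate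
13 | caesium 7-dodecanoyl-2,4-dimethoxy-8-(trifluoromethyl)bicyclo[4.2.0]octa-1,3,5-trien-8-olate (either relative configuration) | CCCCCCCCCCCC(=O)C1c2cc(OC)cc(OC)c2C1([O-])C(F)(F)F.[Cs+] | intermediate
14 | 1-[3,5-dimethoxy-2-(trifluoroacetyl)phenyl]tridecan-2-one | CCCCCCCCCCCC(=O)Cc1cc(OC)cc(OC)c1C(=O)C(F)(F)F | intermediate
15 | 2,4-dimethoxy-6-(2-oxotridecyl)benzoic acid | CCCCCCCCCCCC(=O)Cc1cc(OC)cc(OC)c1C(=O)O | intermediate
16 | 2-hydroxy-4-methoxy-6-(2-oxotridecyl)benzoic acid | CCCCCCCCCCCC(=O)Cc1cc(OC)cc(O)c1C(=O)O | target

## Step count and risks

Total: 7 steps. Longest linear sequence: 6 steps (steps 1, 2, 3, 5, 6, 7); step 4 is a one-step branch.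

**Step 5 (key step).** The strongly stabilised trifluoromethyl diketonate may add to the aryne too slowly, so that aryne self-reaction or fluoride trapping takes over. The aryl anion may be protonated by the acidic diketone before it closes, ending in α-arylation and loss of the trifluoroacetyl group. Fluoride and trace water may also degrade 11 by retro-Claisen cleavage.
Fallback, from 8, rejoining at 15: the aryne would be inserted into the C–C bond of dimethyl malonate (CsF, MeCN), an established acyl-alkylation that by the same regiochemical rule should give methyl 2,4-dimethoxy-6-(2-methoxy-2-oxoethyl)benzoate F1. Saponification (KOH, aq. EtOH, reflux) gives 2-(carboxymethyl)-4,6-dimethoxybenzoic acid F2, and Ac2O closes it to 6,8-dimethoxyisochromane-1,3-dione F3. C-acylation with dodecanoyl chloride (Et3N, MeCN) gives 4-dodecanoyl-6,8-dimethoxyisochromane-1,3-dione F4. Aqueous KOH and cold acidification open the anhydride and decarboxylate the β-keto acid to 15.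

**Step 6.** If hydroxide addition or expulsion of the trifluoromethyl group is slowed by the two ortho substituents, aldol addition of the enolate on the undecyl side of the ketone to the trifluoroacetyl carbonyl may close a six-membered carbocycle. The benzylic position may also oxidise in air under base.
Fallback, from 14, rejoining at 15: the side-chain ketone would first be masked by silyl-transfer ketalisation (1,2-bis(trimethylsilyloxy)ethane, cat. TMSOTf, CH2Cl2, −78 °C) as 1-{2,4-dimethoxy-6-[(2-undecyl-1,3-dioxolan-2-yl)methyl]phenyl}-2,2,2-trifluoroethan-1-one F5. Hydroxide cleavage then gives 2,4-dimethoxy-6-[(2-undecyl-1,3-dioxolan-2-yl)methyl]benzoic acid F6 with no enolisable ketone present. Dilute aqueous HCl in THF returns 15.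

**Step 7.** The Lewis acid may dehydrate the keto acid to its enol lactone. The C4 ether may be cleaved as well on warming, or the product may decarboxylate during work-up.
Fallback, from 15, rejoining at 16: the lactonisation would be made deliberate. Ac2O at 100 °C gives 6,8-dimethoxy-3-undecyl-1H-isochromen-1-one F7. BCl3 cleaves the ether beside the lactone carbonyl to 8-hydroxy-6-methoxy-3-undecyl-1H-isochromen-1-one F8. Aqueous KOH in THF opens the enol lactone, and cold acidification to pH 3 gives 16.

**Step 2.** Lithiation may occur between the two methoxy groups, or twice. The aryllithium may rearrange by carbamoyl migration if the temperature rises.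
Fallback, from 1, rejoining at 8: bromination ortho to the hydroxyl (NBS, CH2Cl2, −78 °C) would give 2-bromo-3,5-dimethoxyphenol F9, to be separated from its 4-bromo isomer. O-silylation with (Me3Si)2NH gives (2-bromo-3,5-dimethoxyphenoxy)trimethylsilane F10. n-BuLi (THF, −78 °C) then causes bromine–lithium exchange and O-to-C silyl migration (retro-Brook rearrangement) to the lithium salt of 7, which Tf2O converts into 8.

## Further compounds

F1 | step 5 | methyl 2,4-dimethoxy-6-(2-methoxy-2-oxoethyl)benzoate | COC(=O)Cc1cc(OC)cc(OC)c1C(=O)OC
F2 | step 5 | 2-(carboxymethyl)-4,6-dimethoxybenzoic acid | OC(=O)Cc1cc(OC)cc(OC)c1C(=O)O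
F3 | step 5 | 6,8-dimethoxyisochromane-1,3-dione | O=C1Cc2cc(OC)cc(OC)c2C(=O)O1
F4 | step 5 | 4-dodecanoyl-6,8-dimethoxyisochromane-1,3-dione | CCCCCCCCCCCC(=O)C1C(=O)OC(=O)c2c(OC)cc(OC)cc12
F5 | step 6 | 1-{2,4-dimethoxy-6-[(2-undecyl-1,3-dioxolan-2-yl)methyl]phenyl}-2,2,2-trifluoroethan-1-one | CCCCCCCCCCCC1(Cc2cc(OC)cc(OC)c2C(=O)C(F)(F)F)OCCO1
F6 | step 6 | 2,4-dimethoxy-6-[(2-undecyl-1,3-dioxolan-2-yl)methyl]benzoic acid | CCCCCCCCCCCC1(Cc2cc(OC)cc(OC)c2C(=O)O)OCCO1
F7 | step 7 | 6,8-dimethoxy-3-undecyl-1H-isochromen-1-one | CCCCCCCCCCCC1=Cc2cc(OC)cc(OC)c2C(=O)O1
F8 | step 7 | 8-hydroxy-6-methoxy-3-undecyl-1H-isochromen-1-one | CCCCCCCCCCCC1=Cc2cc(OC)cc(O)c2C(=O)O1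
F9 | step 2 | 2-bromo-3,5-dimethoxyphenol | COc1cc(O)c(Br)c(OC)c1
F10 | step 2 | (2-bromo-3,5-dimethoxyphenoxy)trimethylsilane | COc1cc(O[Si](C)(C)C)c(Br)c(OC)c1
A1 | alternative 1 | 6-[2,4-dioxo-5-(2-undecyl-1,3-dioxolan-2-yl)pentyl]-2,2-dimethyl-4H-1,3-dioxin-4-one | CCCCCCCCCCCC1(CC(=O)CC(=O)CC2=CC(=O)OC(C)(C)O2)OCCO1
A2 | alternative 1 | 7-hydroxy-2,2-dimethyl-5-[(2-undecyl-1,3-dioxolan-2-yl)methyl]-4H-1,3-benzodioxin-4-one | CCCCCCCCCCCC1(Cc2cc(O)cc3OC(C)(C)OC(=O)c23)OCCO1
A3 | alternative 2 | 2,4-dimethoxy-6-(tridec-1-yn-1-yl)benzoic acid | CCCCCCCCCCCC#Cc1cc(OC)cc(OC)c1C(=O)O
A4 | alternative 2 | 6,8-dimethoxy-3-undecyl-1H-isochromen-1-one | CCCCCCCCCCCC1=Cc2cc(OC)cc(OC)c2C(=O)O1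
A5 | alternative 3 | 1,3-dimethoxy-1-(trimethylsilyloxy)buta-1,3-diene | C=C(OC)C=C(OC)O[Si](C)(C)C
A6 | alternative 3 | methyl 4-(2-undecyl-1,3-dithian-2-yl)but-2-ynoate | CCCCCCCCCCCC1(CC#CC(=O)OC)SCCCS1
A7 | alternative 3 | methyl 2-hydroxy-4-methoxy-6-[(2-undecyl-1,3-dithian-2-yl)methyl]benzoate | CCCCCCCCCCCC1(Cc2cc(OC)cc(O)c2C(=O)OC)SCCCS1
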